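The numbers in the tables are simulated for substances that don't exist; noise was put on by code.

A decade of time is the unit I reckon in, set against a decade of J, since I take the further exchange that consumes J to be pseudo-first-order in J at a given [X], so that its logarithm adds up as the run proceeds.

| flask | Q | X | remark | time |
|---|---|---|---|---|
| Friday's | 0.30 M | 0.60 M | run made earlier |  |
| flask | 0.20 M | 0.600 M |  | 6.0 min |

Friday's run (percent of the Q charged)

| time / s | J / % | Q / % |
|---|---|---|
| 10.0 | 76.8 | 19.3 |
| 25.0 | 88.3 | 4.5 |
| 50.0 | 86.1 | 1.1 |
| 80.0 | 80.6 | 0.2 |
| 120 | 77.4 | 0.7 |

(standard deviation of a reading: 0.5 percentage points)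

- what was read earlier has a scatter of 0.5 percentage points, one standard deviation

- equivalents of X to Q, everything else as given, that leave most J at 6.0 min
- the amount of J then, in percent of the Q charged
- the amount of J with the amounts as given

What do Friday's readings give? Q plus J is what has not gone past J, and its loss in decades, the log10 of the charge over Q plus J, is 0.0595 at 50.0 s and 0.107 at 120 s.

Why plot that against log time? I assume that X is lost mainly by a step second order in itself, so that late [X] falls inversely with time and each decade of time brings an equal exposure to X; Friday's slope, read as the decades of Q plus J lost per decade of time, is 0.126.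

And this flask? Carrying Friday's run on to 6.0 min gives 0.167 decades, and scaling, as a crude guess of my own, by the X spare after the first exchange, 0.400 M here against 0.300 M on Friday, gives 0.223, so I reckon J in this flask near 59.8 %.

Isn't that slope two scattered readings and a guess? Yes, the 80.0 s reading would make it 0.162, so I commit to that figure roughly.

And the best charge? My reckoning ties the loss to spare X, so it points below the charge as given and gives a direction, not a figure; Friday's peak reading of 88.3 % is my guess for the J to hope for.

The forecast named 1.5 equiv with 88 % of J, and 66 % as given, above my figure, holding that “X is lost independently, roughly first-order”.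

The flask gives 1.18 equiv as the best charge, 87.9 % of J there, and 54.9 % of J as given.

    J + X → E + L (k = 0.0160 M⁻¹ s⁻¹)
    Q + X → E + J (k = 0.420 M⁻¹ s⁻¹)
    G ⇌ E, rate k3*(cs3 - [E]) while solid is left; crystals form when [E] > cs3 (solubility = 0.100 M, k = 0.400 s⁻¹)
    2 X → D (k = 0.0190 M⁻¹ s⁻¹)

In this flask the half-life of J by the second exchange at [X] as charged, 1.2 min, is short against the 6.0 min, yet J stands at 54.9 % then, with X down to 6.42 % of its charge. The step from 2 X to D has 73 % of its turnover up to 6.0 min behind it by 1.20 min, and the loss of J comes to 0.260 decades against my 0.223. Read at 2.5 min, the same flask gets from the slope 0.159 decades, or 69.3 % of J, and the computed value is 66.9 %.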